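The numbers in the tables stem from a simulated flask for substances that don't exist; noise was put on by code.

Count the partner.

| setting | red | teal | flask |
|---|---|---|---|
| substrate | 0.050 M | 0.050 M | 0.050 M |
| partner | 0.065 M (fed, over 2.0 h) | 0.065 M (fed, over 2.0 h) | 0.0650 M (fed, over 2.0 h) |
| protic impurity | 0.0067 M | 0.015 M | 0.0100 M |
| remark | run made earlier | run made earlier |  |
| time |  |  | 15 d |

- red (time / d: intermediate / %, target / %): 0.500: 30.5, 1.0; 1.25: 46.4, 6.5; 2.50: 49.1, 14.9; 6.00: 30.2, 30.1; 12.0: 10.8, 43.0
- teal (time / d: intermediate / %, target / %): 0.500: 24.9, 0.6; 1.25: 42.6, 5.8; 2.50: 45.3, 11.5; 6.00: 30.4, 25.6; 12.0: 10.4, 39.9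

(scatter of a reading: 1 percentage point)

- time, not beyond 15 d, at which the flask holds most intermediate
- the amount of intermediate, in percent of the substrate charged, at that time
- earliest time at which at least nineteen twentieths of that best amount are there, in d
- latest time at which they still are, in d



The reckoning here assumes that each protic impurity spends one partner. The flask's charge of partner less its protic impurity is 0.0550 M: call this usable partner, U. Red has 0.0583 M and teal 0.0500 M.

Let r be the mean rate over the first 0.500 d, read as intermediate plus target. Red reads 0.630 /d of its substrate and teal 0.510 /d. Their ratio is 1.24, and the ratio of U is 1.17; a scatter of 1 percentage point per reading does not separate these. Scaled by U, this reckoning puts the flask's mean rate over that time at: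

r = 0.630 /d × 0.0550 M / 0.0583 M = 0.594 /d

Taking the rate as substrate times usable partner, two factors slow it. When half of the substrate is gone:

substrate factor 0.5 × partner factor 0.545 = 0.273

The flask's U exceeds its substrate by 0.00500 M, so by this count substrate is the limiting reagent in the flask. At 2.50 d, U places the flask between teal's 45.3% and red's 49.1%, at 47.6%.

The forecast gives 48% at 2.1 d, with a window from 1.45 d to 3 d. Its ground: “The impurity therefore mainly costs partner and sets the plateau”.

The flask gives 48.1% at 2.10 d, with a window from 1.40 d to 3.07 d.

    substrate + partner → intermediate (k = 0.668 /M/h)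
    intermediate → target (k = 0.0101 /h)
    target ⇌ isomer of the product (K = 1.08, k = 0.0594 /h)
    partner + protic impurity → quenched reagent (k = 11.3 /M/h)

The surplus of U is 7.69% of the partner charge, and the flask holds 7.69% of its partner at 150 d. The neighbouring flask has 0.085 M of substrate and the other charges unchanged. There U is 0.647 of the substrate, which by count leaves 35.3% of the substrate unconverted. The best amount of intermediate in the neighbouring flask is 38.5%, against 48.1% in the flask. At 15.0 d, the neighbouring flask holds 0.0223% of its partner charge and 35.3% of its substrate charge.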